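In a one-step world each J turns one molecule of substrate into Q, so Q, as a fraction of the E and Z charged, equals the J charged over the E and Z charged. That is 30.0% for this flask, and the runs supply one correcting factor, the share of J that ends as Q.

common to all: X 1.7 mM

| run | E | Z | J | remark | time |
|---|---|---|---|---|---|
| south | 14 mM | 14 mM | 6 mM (fed, over 2.5 d) | run made earlier; the fed solution adds 0.25 times the starting volume |  |
| north-west | 22 mM | 22 mM | 6 mM (fed, over 2.5 d) | run made earlier; the fed solution adds 0.25 times the starting volume |  |
| flask | 10 mM | 10 mM | 6.00 mM (fed, over 2.5 d) | the fed solution adds 0.25 times the starting volume | 15 d |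

- south (time / d: E / %, Q / %, Z / %): 1.25: 40.8, 9.6, 44.3; 2.00: 37.9, 15.2, 41.1; 3.00: 36.2, 19.4, 37.2; 5.00: 36.9, 19.7, 37.5; 8.00: 37.3, 19.3, 37.8; 12.0: 36.8, 19.2, 36.8; 20.0: 37.1, 19.8, 36.9
- north-west (time / d: E / %, Q / %, Z / %): 1.25: 44.3, 6.5, 46.2; 2.00: 41.9, 9.7, 44.4; 3.00: 41.4, 12.2, 42.3; 5.00: 41.8, 12.8, 41.3; 8.00: 41.2, 12.7, 41.3; 12.0: 41.5, 12.3, 41.6; 20.0: 41.7, 12.5, 41.5

(standard deviation of a reading: 0.3 percentage points)

- X is single-handed; E and Z are mirror images of each other, charged as a racemate, each of them at the stated concentration
- amounts are per litre of the starting volume; all of the dose is in the solution fed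

* conversion of E and Z together at 15 d
* amount of Q at 15 d, in percent of the E and Z together charged
* amount of Z at 15 d, in percent of the E and Z together charged

Which numbers must be known well? The charges of J and of E and Z enter this reckoning as a ratio, so in it a relative error in either passes straight into Q. Time matters little once the curve is flat: south Q reads 19.4% at 3.00 d and 19.8% at 20.0 d, a difference of 0.4 percentage points against a scatter of 0.3 points. X and the dosing time are the same in both runs and in the flask, so the reckoning needs no value for them. The share itself remains.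

Replacing each flat stretch from 5.00 d onward by its mean gives 0.910 for south and 0.922 for north-west. Their mean, 0.916, is the J yield, the fraction of charged J standing as Q on the plateau. The gap between the two readings of the yield, which carry the scatter, moves this flask's Q by 0.36 points, and that is taken as the size of the error of replacing the curves by their means. The J yield gives this flask Q 27.5%, slightly above the forecast's figure.

The forecast, reasoning “so Q is set by J”, gives conversion 36% (34.5% to 37.5%), Q 27.4% (26.3% to 28.5%) and Z 32% (31.1% to 32.9%).

The flask gives conversion 35.3%, Q 27.3% and Z 32.4%.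

    X + E ⇌ G (K = 260 L mol⁻¹, k = 4400 L mol⁻¹ h⁻¹)
    X + Z ⇌ L (K = 52.0 L mol⁻¹, k = 450 L mol⁻¹ h⁻¹)
    J + G → X + Q (k = 1900 L mol⁻¹ h⁻¹)
    J + L → X + D (k = 830 L mol⁻¹ h⁻¹)
    E ⇌ Z (k = 0.0420 h⁻¹)

During the feed, up to 2.50 d, J consumed G and L, leaving Q 27.0%, D 2.65%, E 30.3% and Z 34.9%. With J, the limiting reagent, at 0% by 7.50 d, E ⇌ Z had brought E and Z to 32.4% each, and Q still reads 27.3% at 150 d. This flask's J yield is 0.911. For a neighbour charged with 15 mM of J, the yield gives Q 68.7%; the computed flask holds 66.2%, a yield of 0.883.

(The runs come from a simulation with constants of no real substance, and the scatter is random.)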